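The earlier runs and the new flask were generated by integration with constants of no real substance, noise included.

If D forms from Z and its way back is left aside, the D in a flask at any time is one constant times the area under the Z curve so far, and that constant can be read from runs already made.

the same everywhere: G 0.50 M
- alder: L 0.34 M; run made earlier
- ash: L 0.75 M; run made earlier
- flask: L 0.500 M; time 15 min

| run | time / min | Z / % | D / % |
|---|---|---|---|
| alder | 1.33 | 7.0 | 0.6 |
| alder | 4.00 | 13.5 | 3.0 |
| alder | 8.00 | 15.1 | 6.3 |
| alder | 10.0 | 14.7 | 8.6 |
| alder | 15.0 | 11.5 | 13.7 |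
| ash | 1.33 | 6.9 | 0.7 |
| ash | 4.00 | 12.7 | 2.8 |
| ash | 8.00 | 14.3 | 6.0 |
| ash | 10.0 | 12.6 | 7.9 |
| ash | 15.0 | 10.0 | 12.3 |

(scatter of a reading: 0.3 percentage points)

- ratio of Z to D at 12 s
- ratio of Z to D at 15 min

- percent here means G units held: one J counts as two
- the numbers in the tables scatter with a standard deviation of 0.3 percentage points
- reactions considered so far: G <-> Z; Z <-> D; G + L -> X; 2 G -> J

The reactions considered so far reach D through Z. I add up the area under Z in straight pieces to 15.0 min and divide cD there by it. This gives 0.0742 min⁻¹ in alder and 0.0731 min⁻¹ in ash, though ash holds twice the L. Their mean is the leak constant k, the first-order rate constant of Z going to D, read as D made per unit of area under Z: 0.0737 min⁻¹.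

Just after the start Z rises in a straight line, so the area is cZ·t/2 and cZ/cD = 2/(k t). Since 12 s is much earlier than the first reading, I commit to 136 for the flask. At 15 min I use the readings directly: the ratio is 0.839 in alder and 0.813 in ash, and a straight line in cL gives 0.829 at the flask's 0.500 M.

The weak link is the first reading. In alder, k times the area up to 1.33 min gives 0.343% of D, but alder reads 0.6% and ash 0.7%, a mean excess of 0.31 percentage points against a scatter of 0.3 points. I read that as scatter and keep 136.

The forecast gives 100 and 0.83. It takes the same readings as weak evidence of a direct route from G to D and, starting from about 130, says “I therefore shade the estimate down”. We part there, and agree at 15 min.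

The flask gives 137 at 12 s and 0.879 at 15 min.

    G ⇌ Z (K = 0.980, k = 0.0670 min⁻¹)
    Z ⇌ D (K = 24.0, k = 0.0720 min⁻¹)
    G + L → X (k = 0.0740 M⁻¹ min⁻¹)
    2 G → J (k = 0.160 M⁻¹ min⁻¹)

The way back from D to Z makes no difference to the early ratio in this flask. At 0.450 min this flask holds 2.76% of Z and 0.0460% of D, a ratio of 60.0, and 2/(k t) gives 60.3.

In the neighbour charged with 2.0 M of G, all else as in this flask, 2/(k t) has no charge in it, so k again gives 136 at 12 s. The computed ratio there is 135.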